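The readings are calculated for substances that don't exist, noise included.

The rate constants of this flask are not given, so the reckoning must come from two runs and from what a charge of substrate buys.

| setting | gamma | alpha | flask |
|---|---|---|---|
| substrate | 0.64 M | 1.3 M | 0.64 M |
| partner A | 0.96 M | 0.96 M | 0.960 M |
| partner B | 1.92 M | 1.92 M | 1.92 M |
| remark | the very flask that is asked about, followed so far | run made earlier |  |
| time |  |  | 40 min |

gamma run (percent of the substrate charged)

| time / min | target / % | substrate / % |
|---|---|---|
| 2.00 | 14.1 | 3.7 |
| 6.00 | 26.6 | 0.4 |
| 12.0 | 27.1 | 0 |
| 15.0 | 27.1 | 0 |
| 25.0 | 28.4 | 0.1 |

alpha run (percent of the substrate charged)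

| time / s | target / % | substrate / % |
|---|---|---|
| 10.0 | 0.2 | 75.6 |
| 25.0 | 2.1 | 44.8 |
| 40.0 | 2.6 | 28.3 |
| 60.0 | 2.6 | 18.9 |
| 90.0 | 6.4 | 11.3 |

(scatter of a reading: 1 percentage point)

- target taken out counts as made
- additions bring no volume worth counting

- dusk: change nothing and wait 20 min more
- spring: at 40 min take out 90% of the target then present, then wait 20 min
- autumn: at 40 min add substrate, 50.0% of the amount charged, then wait 20 min

- target, in percent of the substrate first charged, at 40 min
- the remedy with the largest gain of target, or "none" below 2 percentage points (dusk / spring / autumn / none)
- target present, with what was taken out counted in, in percent of the substrate first charged, after dusk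
- target present, with what was taken out counted in, in percent of the substrate first charged, after spring

**What does the gamma run show?** Target stands nearly flat, at 27.1% after 12.0 min and 28.4% after 25.0 min, a rise of 1.3 percentage points against a scatter of 1 point. Substrate reads 0.1% at that last reading, so this percentage is in effect the selectivity for target.

**Then why not carry that percentage over to fresh substrate?** The alpha run speaks against it. Alpha was charged with twice the substrate of gamma, yet it holds 0.0832 M of target after 90.0 s, while gamma holds 0.0902 M after 2.00 min. In powers of ten, the charge went up by 0.308, and molar target moved by −0.0351.

**So what do you carry instead?** I carry a molar amount. The mean of gamma's last three target readings times its charge gives 0.176 M, which I call the ceiling, the molar target at which gamma's readings level off. My wager for a larger charge of substrate on the same partner A and partner B is that target levels off at this same ceiling, so that the logarithm of the percentage is the logarithm of the ceiling minus the logarithm of the charge.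

**Isn't alpha simply too early?** That is the weak spot. Its last reading comes earlier than gamma's first, with 11.3% of substrate still there and no plateau seen, so the ceiling is a wager.

**What do you commit to?** For 40 min I reckon 27.5%. Gamma's level readings give me no gain to expect from dusk or spring. Autumn adds substrate on the same partners, and by my wager the ceiling stays where it was, so I answer none.

The forecast gives 27.5%, 27.7% after dusk and 28% after spring, and it picks autumn: “Fresh substrate should give 27 % of itself, about +13.5 points, if the partners suffice.” On autumn the forecast and I differ.

The flask holds 29.5% of target at 40 min, and the best remedy is none.

    substrate + open intermediate → side product (k = 0.0940 M⁻¹ s⁻¹)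
    substrate + partner B → open intermediate (k = 0.0130 M⁻¹ s⁻¹)
    partner B + partner A → second intermediate (k = 0.00900 M⁻¹ s⁻¹)
    2 second intermediate → homo product (k = 0.0170 M⁻¹ s⁻¹)
    open intermediate + second intermediate → target (k = 0.0290 M⁻¹ s⁻¹)

That is 0.189 M of target against the ceiling of 0.176 M. Autumn gains 1.5 points, under the mark of 2 points, with partner A at 0% of its charge when the substrate goes in. The neighbour flask charged with 1.6 M of substrate, its partners as in this flask, stands 0.398 of a power of ten above this flask in substrate, so the ceiling gives it 11.0%, and it holds 10.7% after 40.0 min.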